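**Retrosynthetic overview**

1. Target 17 ← acetonide hydrolysis and O-debenzylation of 15 ← C7–C8 disconnection into aldehyde 9 (C8 as enamine nucleophile) and vanillyl p-quinone methide 12 (C7 as electrophile), released in the flask from sulfone 11.
2. Enabling feature: the free C4–OH of guaiacyl ring A is para to the benzylic carbon C7, so C7 can be expressed as the exocyclic CH2 of a p-quinone methide (the quinone-methide reactivity that guaiacyl units show at C7 in lignan biosynthesis); 1,6-addition restores aromatic ring A with its phenol already free.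
3. Aldehyde 9 ← triol 7 ← Seebach alkylation of the pivalaldehyde dioxolanone 2 of (R)-malic acid with benzylic bromide 4, which sets the quaternary carbinol centre C8'.
4. Rings: the target is acyclic and both arene rings are bought. Two temporary rings are formed in this order: a 1,3-dioxolan-4-one (step 1, opened in step 4) and a 1,3-dioxolane acetonide (step 5, opened in step 10).

Key step: step 8

Remark: lignan numbering is used. C7/C8/C9 are the benzylic CH2, the CH and the CH2OH of the half that carries ring A; C7'/C8'/C9' are the corresponding atoms of the half that carries ring B and the tertiary OH. The target is (8R,8'R).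

**Step 1**
Reactants: 1 (R)-malic acid
Product: 2 [(2R,4R)-2-tert-butyl-5-oxo-1,3-dioxolan-4-yl]acetic acid
Conditions: t-BuCHO, TsOH·H2O (cat.), H2SO4 (cat.), pentane, reflux, Dean–Stark; recrystallisation
Reagents that add atoms: pivalaldehyde, CC(C)(C)C=O
Why: Acid-catalysed acetalisation of the α-hydroxy acid unit (Seebach self-regeneration-of-stereocentres template) closes the five-membered dioxolanone in preference to the six-membered dioxanone, and the cis isomer (tert-butyl and CH2CO2H on the same face, new acetal centre 2R) is the favoured, crystalline one while the malic acid centre is untouched.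

**Step 2**
Reactants: 3 [4-(benzyloxy)-3-methoxyphenyl]methanol
Product: 4 1-(benzyloxy)-4-(bromomethyl)-2-methoxybenzene
Conditions: PBr3 (0.4 equiv), Et2O, 0 °C
Reagents that add atoms: phosphorus tribromide, BrP(Br)Br
Why: Bromination of an electron-rich benzylic alcohol through its phosphite ester is a standard substitution that leaves the aryl benzyl ether intact at 0 °C.

**Step 3**
Reactants: 2 [(2R,4R)-2-tert-butyl-5-oxo-1,3-dioxolan-4-yl]acetic acid, 4 1-(benzyloxy)-4-(bromomethyl)-2-methoxybenzene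
Product: 6 {(2R,4R)-4-[4-(benzyloxy)-3-methoxybenzyl]-2-tert-butyl-5-oxo-1,3-dioxolan-4-yl}acetic acid, via dilithium enolate 5 (not isolated)
Conditions: LiN(SiMe3)2 (2.1 equiv), THF, −78 °C; then 4, −78 to −20 °C; aq. HCl work-up
Reagents that add atoms: none
Why: Seebach alkylation with self-regeneration of the stereocentre: the ring enolate in 5 is planar at C4 and the bromide approaches anti to the tert-butyl group of the intact acetal centre, so the benzyl group enters trans to tert-butyl with net retention and sets the quaternary centre (future C8') as 4R.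

**Step 4**
Reactants: 6 {(2R,4R)-4-[4-(benzyloxy)-3-methoxybenzyl]-2-tert-butyl-5-oxo-1,3-dioxolan-4-yl}acetic acid
Product: 7 (2R)-2-[4-(benzyloxy)-3-methoxybenzyl]butane-1,2,4-triol
Conditions: LiAlH4, THF, 0 °C to reflux; Fieser work-up
Reagents that add atoms: none
Why: Hydride reduction takes the carboxylate and the dioxolanone carbonyl to the two primary alcohols while the acylal collapses and frees the tertiary hydroxyl (pivalaldehyde is reduced to neopentyl alcohol); the quaternary centre is not involved.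

**Step 5**
Reactants: 7 (2R)-2-[4-(benzyloxy)-3-methoxybenzyl]butane-1,2,4-triol
Product: 8 2-{(4R)-4-[4-(benzyloxy)-3-methoxybenzyl]-2,2-dimethyl-1,3-dioxolan-4-yl}ethan-1-ol
Conditions: Me2C(OMe)2, PPTS (cat.), acetone, rt
Reagents that add atoms: 2,2-dimethoxypropane, COC(C)(C)OC
Why: Transketalisation under thermodynamic control should favour the five-membered acetonide of the 1,2-diol over the six-membered dioxane of the 2,4-diol, which leaves the C4 primary alcohol free.

**Step 6**
Reactants: 8 2-{(4R)-4-[4-(benzyloxy)-3-methoxybenzyl]-2,2-dimethyl-1,3-dioxolan-4-yl}ethan-1-ol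
Product: 9 2-{(4R)-4-[4-(benzyloxy)-3-methoxybenzyl]-2,2-dimethyl-1,3-dioxolan-4-yl}acetaldehyde
Conditions: TEMPO (10 mol %), PhI(OAc)2 (1.1 equiv), CH2Cl2, rt
Reagents that add atoms: none
Why: Oxoammonium (TEMPO) oxidation of a primary alcohol stops at the aldehyde under nearly neutral conditions that the acetonide, the benzyl ether and the β-alkoxy aldehyde should tolerate.

**Step 7**
Reactants: 10 4-(hydroxymethyl)-2-methoxyphenol (vanillyl alcohol)
Product: 11 2-methoxy-4-[(4-methylbenzenesulfonyl)methyl]phenol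
Conditions: TolSO2Na (2 equiv), HCO2H/H2O, rt
Reagents that add atoms: sodium 4-methylbenzenesulfinate, [Na+].[O-]S(=O)c1ccc(C)cc1
Why: Acid-promoted SN1-type substitution: the p-hydroxybenzylic cation is captured at sulfur by sulfinate to give a bench-stable sulfone that serves as a quinone methide precursor.

**Step 8**
Reactants: 9 2-{(4R)-4-[4-(benzyloxy)-3-methoxybenzyl]-2,2-dimethyl-1,3-dioxolan-4-yl}acetaldehyde, 11 2-methoxy-4-[(4-methylbenzenesulfonyl)methyl]phenol
Product: 15 (2R)-2-{(4R)-4-[4-(benzyloxy)-3-methoxybenzyl]-2,2-dimethyl-1,3-dioxolan-4-yl}-3-(4-hydroxy-3-methoxyphenyl)propan-1-ol, via quinone methide 12 (not isolated), via enamine 13 (not isolated), via aldehyde 14 (not isolated)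
Conditions: (S)-2-[diphenyl(trimethylsilyloxy)methyl]pyrrolidine (20 mol %), Na2CO3 (1.5 equiv), CH2Cl2, 0 °C to rt, 11 (1.3 equiv) added in portions; then MeOH, NaBH4, 0 °C
Reagents that add atoms: none
Why: Na2CO3 deprotonates the phenol of 11 and sulfinate leaves in a 1,6-elimination that releases the p-quinone methide 12 slowly, while the amine condenses with 9 to the E-enamine 13; the enamine carbon (C8) adds to the exocyclic CH2 (C7) of 12 in a 1,6-conjugate addition driven by re-aromatisation of ring A to the free guaiacol, and hydrolysis of the iminium gives aldehyde 14 and returns the catalyst. The closest known reaction type is the secondary-amine-catalysed asymmetric α-alkylation of aldehydes by 1,6-addition of their enamines to para-quinone methides, joined here to the known base-induced release of quinone methides from hydroxybenzyl sulfones. No ring is closed. The new stereocentre C8 is set by the catalyst: in the s-trans E-enamine the CPh2(OSiMe3) arm covers one face and 12 is taken up on the other, which should give the (2S)-aldehyde 14, reduced by NaBH4 in the same pot before it can epimerise to the (2R)-alcohol 15. The step needs C-alkylation at C7 in preference to O- or N-capture and oligomerisation of 12, and it needs a single alkylation: the O- and N-adducts of 12 are hydroxybenzyl ethers and amines that can revert to 12, the slow release from the sulfone keeps 12 dilute, and the α-branched aldehyde 14 no longer forms an enamine readily. The ketal oxygen on C8' is a poor leaving group under carbonate, which should hold back β-elimination from 13, and the benzyl ether on ring B leaves ring A as the only ring able to form a quinone methide.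

**Step 9**
Reactants: 15 (2R)-2-{(4R)-4-[4-(benzyloxy)-3-methoxybenzyl]-2,2-dimethyl-1,3-dioxolan-4-yl}-3-(4-hydroxy-3-methoxyphenyl)propan-1-ol
Product: 16 (2R)-3-(4-hydroxy-3-methoxyphenyl)-2-[(4R)-4-(4-hydroxy-3-methoxybenzyl)-2,2-dimethyl-1,3-dioxolan-4-yl]propan-1-ol
Conditions: H2 (1 atm), Pd/C (10 % Pd on carbon), EtOAc/MeOH, rt
Reagents that add atoms: none
Why: Catalytic hydrogenolysis cleaves only the benzylic C–O bond of the aryl benzyl ether; the acetonide, the aryl methyl ethers and the C-benzyl bonds are inert and no stereocentre is touched.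

**Step 10**
Reactants: 16 (2R)-3-(4-hydroxy-3-methoxyphenyl)-2-[(4R)-4-(4-hydroxy-3-methoxybenzyl)-2,2-dimethyl-1,3-dioxolan-4-yl]propan-1-ol
Product: 17 (2R,3R)-2,3-bis(4-hydroxy-3-methoxybenzyl)butane-1,2,4-triol (CNP0129855.2)
Conditions: AcOH/H2O (4:1), 40 °C
Reagents that add atoms: none
Why: Acid-catalysed ketal hydrolysis frees the tertiary and primary hydroxyls, and the mild aqueous acid should avoid cyclodehydration of the 1,4-diol.

**Compound list**

1 | (R)-malic acid | O[C@H](CC(=O)O)C(=O)O | starting material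
2 | [(2R,4R)-2-tert-butyl-5-oxo-1,3-dioxolan-4-yl]acetic acid | CC(C)(C)[C@@H]1O[C@H](CC(O)=O)C(=O)O1 | intermediate
3 | [4-(benzyloxy)-3-methoxyphenyl]methanol | COc1cc(CO)ccc1OCc1ccccc1 | starting material
4 | 1-(benzyloxy)-4-(bromomethyl)-2-methoxybenzene | COc1cc(CBr)ccc1OCc1ccccc1 | intermediate
5 | dilithium enolate of 2 (lithium carboxylate and lithium ring enolate, acetal centre retained) | [Li+].[Li+].CC(C)(C)[C@@H]1OC(CC([O-])=O)=C([O-])O1 | intermediate
6 | {(2R,4R)-4-[4-(benzyloxy)-3-methoxybenzyl]-2-tert-butyl-5-oxo-1,3-dioxolan-4-yl}acetic acid | CC(C)(C)[C@@H]1O[C@](Cc2ccc(OCc3ccccc3)c(OC)c2)(CC(O)=O)C(=O)O1 | intermediate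
7 | (2R)-2-[4-(benzyloxy)-3-methoxybenzyl]butane-1,2,4-triol | OC[C@](O)(CCO)Cc1ccc(OCc2ccccc2)c(OC)c1 | intermediate
8 | 2-{(4R)-4-[4-(benzyloxy)-3-methoxybenzyl]-2,2-dimethyl-1,3-dioxolan-4-yl}ethan-1-ol | CC1(C)OC[C@](CCO)(Cc2ccc(OCc3ccccc3)c(OC)c2)O1 | intermediate
9 | 2-{(4R)-4-[4-(benzyloxy)-3-methoxybenzyl]-2,2-dimethyl-1,3-dioxolan-4-yl}acetaldehyde | CC1(C)OC[C@](CC=O)(Cc2ccc(OCc3ccccc3)c(OC)c2)O1 | intermediate
10 | 4-(hydroxymethyl)-2-methoxyphenol (vanillyl alcohol) | COc1cc(CO)ccc1O | starting material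
11 | 2-methoxy-4-[(4-methylbenzenesulfonyl)methyl]phenol | COc1cc(CS(=O)(=O)c2ccc(C)cc2)ccc1O | intermediate
12 | 2-methoxy-4-methylidenecyclohexa-2,5-dien-1-one (vanillyl p-quinone methide) | COC1=CC(=C)C=CC1=O | intermediate
13 | (2S)-1-[(E)-2-{(4R)-4-[4-(benzyloxy)-3-methoxybenzyl]-2,2-dimethyl-1,3-dioxolan-4-yl}ethenyl]-2-[diphenyl(trimethylsilyloxy)methyl]pyrrolidine (E-enamine of 9) | C[Si](C)(C)OC(c1ccccc1)(c1ccccc1)[C@@H]1CCCN1/C=C/[C@]1(Cc2ccc(OCc3ccccc3)c(OC)c2)COC(C)(C)O1 | intermediate
14 | (2S)-2-{(4R)-4-[4-(benzyloxy)-3-methoxybenzyl]-2,2-dimethyl-1,3-dioxolan-4-yl}-3-(4-hydroxy-3-methoxyphenyl)propanal | COc1cc(C[C@H](C=O)[C@]2(OC(C)(C)OC2)Cc3ccc(OCc4ccccc4)c(OC)c3)ccc1O | intermediate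
15 | (2R)-2-{(4R)-4-[4-(benzyloxy)-3-methoxybenzyl]-2,2-dimethyl-1,3-dioxolan-4-yl}-3-(4-hydroxy-3-methoxyphenyl)propan-1-ol | COc1cc(C[C@H](CO)[C@]2(OC(C)(C)OC2)Cc3ccc(OCc4ccccc4)c(OC)c3)ccc1O | intermediate
16 | (2R)-3-(4-hydroxy-3-methoxyphenyl)-2-[(4R)-4-(4-hydroxy-3-methoxybenzyl)-2,2-dimethyl-1,3-dioxolan-4-yl]propan-1-ol | COc1cc(C[C@H](CO)[C@]2(OC(C)(C)OC2)Cc3ccc(O)c(OC)c3)ccc1O | intermediate
17 | (2R,3R)-2,3-bis(4-hydroxy-3-methoxybenzyl)butane-1,2,4-triol | COc1cc(C[C@H](CO)[C@@](O)(CO)Cc2ccc(O)c(OC)c2)ccc1O | target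

**Step count**

Total: 10 steps. Longest linear sequence: 8 steps (1, 3, 4, 5, 6, 8, 9, 10) from (R)-malic acid.

**Steps most likely to fail**

Step 8. Several processes could erode the result:
- β-elimination of the ketal oxygen from the enamine or iminium, which would open the dioxolane;
- slow enamine formation next to the quaternary centre, which lets the quinone methide oligomerise or be captured at oxygen;
- a mismatched influence of C8' on the facial selectivity;
- epimerisation of 14 before reduction.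

The fallback forms the same C7–C8 bond by an auxiliary-controlled enolate alkylation. It sets out from aldehyde 9 and returns at 16. Pinnick oxidation (NaClO2, NaH2PO4, 2-methylbut-2-ene, t-BuOH/H2O) would give 2-{(4R)-4-[4-(benzyloxy)-3-methoxybenzyl]-2,2-dimethyl-1,3-dioxolan-4-yl}acetic acid F1. N-acylation of (4S)-4-benzyl-1,3-oxazolidin-2-one (t-BuCOCl, Et3N, LiCl, THF) would give (4S)-4-benzyl-3-(2-{(4R)-4-[4-(benzyloxy)-3-methoxybenzyl]-2,2-dimethyl-1,3-dioxolan-4-yl}acetyl)-1,3-oxazolidin-2-one F2. Deprotonation with NaN(SiMe3)2 in THF at −78 °C and alkylation with bromide 4 is an Evans asymmetric alkylation, in which the chelated Z-enolate is attacked anti to the benzyl group of the auxiliary. It should give (4S)-4-benzyl-3-[(2S)-3-[4-(benzyloxy)-3-methoxyphenyl]-2-{(4R)-4-[4-(benzyloxy)-3-methoxybenzyl]-2,2-dimethyl-1,3-dioxolan-4-yl}propanoyl]-1,3-oxazolidin-2-one F3, with the same spatial arrangement at C8 as in 15. LiBH4 in THF/MeOH would remove the auxiliary reductively to (2R)-3-[4-(benzyloxy)-3-methoxyphenyl]-2-{(4R)-4-[4-(benzyloxy)-3-methoxybenzyl]-2,2-dimethyl-1,3-dioxolan-4-yl}propan-1-ol F4. H2 over Pd/C would then cleave both benzyl ethers to give 16.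

Step 3. The dianion may decompose on warming (β-elimination, ketene formation) or alkylate sluggishly, and the electron-rich benzylic bromide may ionise and polymerise, so conversion and diastereoselectivity could both suffer.

The fallback builds C8' by reagent-controlled epoxidation instead of enolate alkylation. It sets out from bromide 4 and returns at triol 7. Alkylation of triethyl phosphonoacetate (NaH, THF) would give ethyl 3-[4-(benzyloxy)-3-methoxyphenyl]-2-(diethoxyphosphoryl)propanoate F5. Horner–Wadsworth–Emmons methylenation (aq. HCHO, K2CO3) would give ethyl 2-[4-(benzyloxy)-3-methoxybenzyl]prop-2-enoate F6. Reduction with i-Bu2AlH (CH2Cl2, −78 °C) would give 2-[4-(benzyloxy)-3-methoxybenzyl]prop-2-en-1-ol F7. Sharpless asymmetric epoxidation (Ti(OiPr)4, L-(+)-diethyl tartrate, t-BuOOH, 4 Å sieves, CH2Cl2, −20 °C) should give {(2S)-2-[4-(benzyloxy)-3-methoxybenzyl]oxiran-2-yl}methanol F8. The choice of L-(+)-tartrate rests on its known preference for (2S)-epoxy alcohols and should be confirmed on the first batch. Opening at the terminal epoxide CH2 with (i-PrO)Me2SiCH2MgCl and CuI (cat.) in THF would give (2R)-2-[4-(benzyloxy)-3-methoxybenzyl]-4-[dimethyl(propan-2-yloxy)silyl]butane-1,2-diol F9. Tamao oxidation (H2O2, KF, KHCO3, THF/MeOH) would then give 7.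

Step 5. Ketalisation may not be regioselective: a six-membered dioxane across the 2,4-diol or open mixed ketals at the primary hydroxyls would divert material.

The fallback differentiates the two primary hydroxyls before the ketal is made. It sets out from triol 7 and returns at 8. Selective silylation of the less hindered C4 hydroxyl (t-BuPh2SiCl, imidazole, CH2Cl2, 0 °C; the C1 hydroxyl is neopentylic) would give (2R)-2-[4-(benzyloxy)-3-methoxybenzyl]-4-[(tert-butyldiphenylsilyl)oxy]butane-1,2-diol F10. Acetonide formation (Me2C(OMe)2, PPTS) on the only remaining diol would give tert-butyl(2-{(4R)-4-[4-(benzyloxy)-3-methoxybenzyl]-2,2-dimethyl-1,3-dioxolan-4-yl}ethoxy)diphenylsilane F11. Bu4NF in THF would then give 8.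

**Further compounds**

F1 | step 8 | 2-{(4R)-4-[4-(benzyloxy)-3-methoxybenzyl]-2,2-dimethyl-1,3-dioxolan-4-yl}acetic acid | CC1(C)OC[C@](CC(=O)O)(Cc2ccc(OCc3ccccc3)c(OC)c2)O1
F2 | step 8 | (4S)-4-benzyl-3-(2-{(4R)-4-[4-(benzyloxy)-3-methoxybenzyl]-2,2-dimethyl-1,3-dioxolan-4-yl}acetyl)-1,3-oxazolidin-2-one | CC1(C)OC[C@](CC(=O)N2[C@@H](Cc3ccccc3)COC2=O)(Cc4ccc(OCc5ccccc5)c(OC)c4)O1
F3 | step 8 | (4S)-4-benzyl-3-[(2S)-3-[4-(benzyloxy)-3-methoxyphenyl]-2-{(4R)-4-[4-(benzyloxy)-3-methoxybenzyl]-2,2-dimethyl-1,3-dioxolan-4-yl}propanoyl]-1,3-oxazolidin-2-one | COc1cc(C[C@H](C(=O)N2[C@@H](Cc3ccccc3)COC2=O)[C@]4(OC(C)(C)OC4)Cc5ccc(OCc6ccccc6)c(OC)c5)ccc1OCc7ccccc7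
F4 | step 8 | (2R)-3-[4-(benzyloxy)-3-methoxyphenyl]-2-{(4R)-4-[4-(benzyloxy)-3-methoxybenzyl]-2,2-dimethyl-1,3-dioxolan-4-yl}propan-1-ol | COc1cc(C[C@H](CO)[C@]2(OC(C)(C)OC2)Cc3ccc(OCc4ccccc4)c(OC)c3)ccc1OCc5ccccc5
F5 | step 3 | ethyl 3-[4-(benzyloxy)-3-methoxyphenyl]-2-(diethoxyphosphoryl)propanoate (racemic) | CCOC(=O)C(Cc1ccc(OCc2ccccc2)c(OC)c1)P(=O)(OCC)OCC
F6 | step 3 | ethyl 2-[4-(benzyloxy)-3-methoxybenzyl]prop-2-enoate | CCOC(=O)C(=C)Cc1ccc(OCc2ccccc2)c(OC)c1
F7 | step 3 | 2-[4-(benzyloxy)-3-methoxybenzyl]prop-2-en-1-ol | OCC(=C)Cc1ccc(OCc2ccccc2)c(OC)c1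
F8 | step 3 | {(2S)-2-[4-(benzyloxy)-3-methoxybenzyl]oxiran-2-yl}methanol | OC[C@@]1(Cc2ccc(OCc3ccccc3)c(OC)c2)CO1
F9 | step 3 | (2R)-2-[4-(benzyloxy)-3-methoxybenzyl]-4-[dimethyl(propan-2-yloxy)silyl]butane-1,2-diol | OC[C@](O)(CC[Si](C)(C)OC(C)C)Cc1ccc(OCc2ccccc2)c(OC)c1
F10 | step 5 | (2R)-2-[4-(benzyloxy)-3-methoxybenzyl]-4-[(tert-butyldiphenylsilyl)oxy]butane-1,2-diol | OC[C@](O)(CCO[Si](c1ccccc1)(c1ccccc1)C(C)(C)C)Cc1ccc(OCc2ccccc2)c(OC)c1
F11 | step 5 | tert-butyl(2-{(4R)-4-[4-(benzyloxy)-3-methoxybenzyl]-2,2-dimethyl-1,3-dioxolan-4-yl}ethoxy)diphenylsilane | CC1(C)OC[C@](CCO[Si](c2ccccc2)(c2ccccc2)C(C)(C)C)(Cc3ccc(OCc4ccccc4)c(OC)c3)O1
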